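**Retrosynthetic overview**
- The last event is a global desilylation. Before it, the ketone C(=O)–C(aryl) bond is cut to give mono-silylated hydroquinone and a spiro-succinic anhydride of the oxepine. The two are joined in one flask by O-acylation and a photo-Fries 1,3-acyl shift.
- Enabling feature: the ketone carbonyl and the C2 carboxyl are 1,4-related across quaternary C2 of the oxepine ring (a 2-oxysuccinyl unit). They therefore close to a five-membered anhydride spiro-fused at C2, in which only the CH2-flanked carbonyl is accessible. The ketone also sits ortho to a phenol oxygen of the 1,4-dioxygenated benzene ring with the para carbon blocked, so an O-to-C acyl shift can reach only the required ring carbon.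
- The anhydride comes from the diacid. Oxepine C5=C6 is made by ring-closing metathesis, and the C2–O–C7 ether by palladium-catalysed allylic etherification of a tertiary alcohol.
- Quaternary C2 (R) comes from a copper bis(oxazoline) Mukaiyama aldol of methyl 2-oxohex-5-enoate. The side chain comes from homoprenyl bromide (E-selective Riley oxidation) and propargyl alcohol (carbomagnesiation).
- Ring order: the benzene ring is bought as hydroquinone, the oxepine ring is closed in step 9, and the temporary anhydride ring is closed in step 11 and opened again in step 13.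

Key step: step 13

Assumption: the sense of induction of the copper bis(oxazoline) aldol with the butenyl keto ester is taken to be the one established for pyruvate esters (S,S ligand gives the S adduct), so the R,R ligand is used.

Step 1
Reactants: 1 5-bromo-2-methylpent-2-ene
Product: 2 (E)-5-bromo-2-methylpent-2-en-1-ol
Conditions: SeO2 (0.2 equiv), t-BuOOH (2.5 equiv), salicylic acid (0.1 equiv), CH2Cl2, 0 to 23 °C
Reagents that add atoms: tert-butyl hydroperoxide, CC(C)(C)OO (oxygen atom, relayed through SeO2, O=[Se]=O)
Why: Riley oxidation (ene reaction of SeO2 followed by a [2,3]-sigmatropic shift) should hydroxylate the methyl group trans to the chain of the only alkene, which sets the E geometry of the side-chain allylic alcohol, while the primary bromide is inert.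

Step 2
Reactants: 2 (E)-5-bromo-2-methylpent-2-en-1-ol
Product: 3 (E)-(5-bromo-2-methylpent-2-enyloxy)(tert-butyl)dimethylsilane
Conditions: TBSCl, imidazole, CH2Cl2, 0 to 23 °C
Reagents that add atoms: tert-butyldimethylsilyl chloride, CC(C)(C)[Si](C)(C)Cl
Why: Imidazole-promoted silylation masks the allylic alcohol as a TBS ether that should survive organomagnesium, palladium, ruthenium, hydroxide and light and leaves only in the last step.

Step 3
Reactants: 3 (E)-(5-bromo-2-methylpent-2-enyloxy)(tert-butyl)dimethylsilane; 4 prop-2-yn-1-ol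
Product: 8 (E)-7-(tert-butyldimethylsilyloxy)-6-methyl-2-methylidenehept-5-en-1-ol, via Grignard reagent 5 (not isolated), via magnesium alkoxide 6 (not isolated), via alkenylmagnesium chelate 7 (not isolated)
Conditions: 3, Mg, THF, 23 to 40 °C; 4, MeMgCl (1.0 equiv), THF, 0 °C; both solutions combined, CuI (10 mol %), THF/Et2O, 0 to 23 °C; aq. NH4Cl
Reagents that add atoms: none
Why: Copper-catalysed carbomagnesiation of propargyl alcohol, in which the magnesium alkoxide directs the alkyl group of 5 to the internal alkyne carbon and magnesium to the terminal one (chelate 7), so that protonolysis should give the 2-substituted allylic alcohol with the E-alkene untouched.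

Step 4
Reactants: 8 (E)-7-(tert-butyldimethylsilyloxy)-6-methyl-2-methylidenehept-5-en-1-ol
Product: 9 tert-butyl (E)-7-(tert-butyldimethylsilyloxy)-6-methyl-2-methylidenehept-5-enyl carbonate
Conditions: Boc2O, DMAP (10 mol %), CH2Cl2, 0 to 23 °C
Reagents that add atoms: di-tert-butyl dicarbonate, CC(C)(C)OC(=O)OC(=O)OC(C)(C)C
Why: DMAP-catalysed O-acylation turns the alcohol into an allyl tert-butyl carbonate, a leaving group that ionises with zerovalent palladium and releases its own base.

Step 5
Reactants: 10 S-tert-butyl thioacetate
Product: 12 1-(tert-butylsulfanyl)-1-(trimethylsilyloxy)ethene, via lithium enolate 11 (not isolated)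
Conditions: LiN(i-Pr)2, THF, -78 °C; TMSCl, -78 to 0 °C
Reagents that add atoms: trimethylsilyl chloride, C[Si](C)(C)Cl
Why: Kinetic deprotonation of the thioester and O-silylation of lithium enolate 11 give the silyl ketene thioacetal needed for a Mukaiyama aldol.

Step 6
Reactants: 13 dimethyl oxalate; 14 but-3-enylmagnesium bromide
Product: 15 methyl 2-oxohex-5-enoate
Conditions: 13 (1.5 equiv), THF/Et2O, -78 °C; aq. NH4Cl at -78 °C
Reagents that add atoms: none
Why: Mono-addition of a Grignard reagent to excess dialkyl oxalate at low temperature is the standard route to alpha-keto esters, since a second addition is suppressed until the quench.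

Step 7
Reactants: 15 methyl 2-oxohex-5-enoate; 12 1-(tert-butylsulfanyl)-1-(trimethylsilyloxy)ethene
Product: 17 methyl (2R)-2-[2-(tert-butylsulfanyl)-2-oxoethyl]-2-hydroxyhex-5-enoate, via trimethylsilyl ether 16 (not isolated)
Conditions: Cu(OTf)2 (10 mol %), (R,R)-t-Bu-box [2,2'-(propane-2,2-diyl)bis((4R)-4-tert-butyl-4,5-dihydrooxazole), 11 mol %], THF, -78 °C; then 1 M HCl, THF, 23 °C
Reagents that add atoms: none
Why: Catalytic enantioselective Mukaiyama aldol in which keto ester 15 chelates divalent copper through both carbonyl oxygens in a square-planar bis(oxazoline) complex, the tert-butyl groups of the R,R ligand block the Si face of the ketone, and attack of 12 on the Re face should set quaternary C2 as R, acid then cleaving silyl ether 16.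

Step 8
Reactants: 17 methyl (2R)-2-[2-(tert-butylsulfanyl)-2-oxoethyl]-2-hydroxyhex-5-enoate; 9 tert-butyl (E)-7-(tert-butyldimethylsilyloxy)-6-methyl-2-methylidenehept-5-enyl carbonate
Product: 18 methyl (2R)-2-[2-(tert-butylsulfanyl)-2-oxoethyl]-2-[(E)-7-(tert-butyldimethylsilyloxy)-6-methyl-2-methylidenehept-5-enyloxy]hex-5-enoate
Conditions: Pd2(dba)3 (2.5 mol %), dppb (6 mol %), THF, 65 °C
Reagents that add atoms: none
Why: Tsuji-Trost allylic etherification of the kind used for hindered tertiary alcohols, in which zerovalent palladium ionises 9, the released tert-butoxide deprotonates the more acidic alpha-hydroxy ester so that only catalytic alkoxide is present (little chance for retro-aldol), both termini of the 2-substituted allyl ligand are the same CH2 group so only one ether can form, and C2 is untouched.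

Step 9
Reactants: 18 methyl (2R)-2-[2-(tert-butylsulfanyl)-2-oxoethyl]-2-[(E)-7-(tert-butyldimethylsilyloxy)-6-methyl-2-methylidenehept-5-enyloxy]hex-5-enoate
Product: 19 methyl (2R)-2-[2-(tert-butylsulfanyl)-2-oxoethyl]-6-[(E)-5-(tert-butyldimethylsilyloxy)-4-methylpent-3-enyl]-2,3,4,7-tetrahydrooxepine-2-carboxylate
Conditions: second-generation Grubbs catalyst (5 mol %), CH2Cl2 (2 mM), 40 °C
Reagents that add atoms: none
Why: Ring-closing metathesis in which the carbene loads on the terminal butenyl alkene and closes on the 1,1-disubstituted allyl ether alkene to the seven-membered ring (helped by the Thorpe-Ingold effect of quaternary C2), whereas the trisubstituted side-chain alkene is too hindered and could only give a ten-membered ring.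

Step 10
Reactants: 19 methyl (2R)-2-[2-(tert-butylsulfanyl)-2-oxoethyl]-6-[(E)-5-(tert-butyldimethylsilyloxy)-4-methylpent-3-enyl]-2,3,4,7-tetrahydrooxepine-2-carboxylate
Product: 20 (2R)-2-(carboxymethyl)-6-[(E)-5-(tert-butyldimethylsilyloxy)-4-methylpent-3-enyl]-2,3,4,7-tetrahydrooxepine-2-carboxylic acid
Conditions: LiOH (8 equiv), THF/MeOH/H2O, 23 to 50 °C; then 1 M HCl to pH 3, 0 °C
Reagents that add atoms: lithium hydroxide, [Li+].[OH-]
Why: Saponification takes the unhindered thioester first, after which the resulting carboxylate can no longer trigger beta-elimination of the ring oxygen, and then takes the hindered but alpha-alkoxy-activated methyl ester, while C2 bears no hydrogen and cannot epimerise.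

Step 11
Reactants: 20 (2R)-2-(carboxymethyl)-6-[(E)-5-(tert-butyldimethylsilyloxy)-4-methylpent-3-enyl]-2,3,4,7-tetrahydrooxepine-2-carboxylic acid
Product: 21 (5R)-8-[(E)-5-(tert-butyldimethylsilyloxy)-4-methylpent-3-enyl]-2,6-dioxaspiro[4.6]undec-8-ene-1,3-dione
Conditions: DCC (1.05 equiv), CH2Cl2, 0 to 23 °C; filtration, used crude
Reagents that add atoms: none
Why: Carbodiimide dehydration of a 2,2-disubstituted succinic acid closes the five-membered anhydride readily (gem-disubstituent effect) under neutral conditions that spare the silyl ether and both alkenes.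

Step 12
Reactants: 22 hydroquinone
Product: 23 4-(tert-butyldimethylsilyloxy)phenol
Conditions: 22 (3 equiv), TBSCl (1 equiv), imidazole (1.2 equiv), DMF, 0 to 23 °C
Reagents that add atoms: tert-butyldimethylsilyl chloride, CC(C)(C)[Si](C)(C)Cl
Why: Statistical monosilylation with excess diol, the water-soluble surplus being washed out, blocks one oxygen so that neither double acylation nor quinone formation can occur in the next step.

Step 13
Reactants: 21 (5R)-8-[(E)-5-(tert-butyldimethylsilyloxy)-4-methylpent-3-enyl]-2,6-dioxaspiro[4.6]undec-8-ene-1,3-dione; 23 4-(tert-butyldimethylsilyloxy)phenol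
Product: 25 (2R)-2-{2-[5-(tert-butyldimethylsilyloxy)-2-hydroxyphenyl]-2-oxoethyl}-6-[(E)-5-(tert-butyldimethylsilyloxy)-4-methylpent-3-enyl]-2,3,4,7-tetrahydrooxepine-2-carboxylic acid, via aryl hemisuccinate 24 (not isolated)
Conditions: Et3N (1.1 equiv), MeCN, 23 to 40 °C; then CF3CO2H (1.1 equiv), dilution with degassed MeCN to 5 mM, hν (254 nm, low-pressure Hg lamps, quartz), Ar, 23 °C
Reagents that add atoms: none
Why: Et3N-assisted attack of phenol 23 opens the five-membered anhydride ring of 21 at the carbonyl flanked by CH2, because the other carbonyl hangs on the fully substituted spiro carbon (oxepine C2) and is shielded as in a pivalic mixed anhydride, so the C2 carboxylic acid is set free and aryl ester 24 forms with the future phenol oxygen as the tether. Light of 254 nm is absorbed only by the aryl ester, whose singlet state breaks the ArO–C(=O) bond to a solvent-caged acyl/phenoxyl radical pair that recombines at the ortho carbon and tautomerises to the hydrogen-bonded o-hydroxyaryl ketone, which is a photo-Fries rearrangement, the closest known case being 4-alkoxyphenyl alkanoates going to 2-acyl-4-alkoxyphenols. No ring is closed (one temporary ring is opened) and no stereocenter is made, and no bond at C2 is touched, so its R configuration is carried through. Site selectivity on the arene is built into 24, since the para carbon carries OTBS and the two ortho carbons are equivalent, so only the 2-acyl-1,4-dioxygenated pattern can arise. Chemoselectivity rests on the transparency of both trisubstituted alkenes, the acid and the silyl ethers at 254 nm, on cage recombination being faster than decarbonylation of an acyl radical that would give a primary alkyl radical, and on fast excited-state proton transfer that protects the product. The medium stays neutral and metal-free, so the base-labile beta-alkoxy ketone (retro-oxa-Michael opening of the oxepine) is never at risk, and every atom of both partners ends up in 25.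

Step 14
Reactants: 25 (2R)-2-{2-[5-(tert-butyldimethylsilyloxy)-2-hydroxyphenyl]-2-oxoethyl}-6-[(E)-5-(tert-butyldimethylsilyloxy)-4-methylpent-3-enyl]-2,3,4,7-tetrahydrooxepine-2-carboxylic acid
Product: 26 (2R)-2-[2-(2,5-dihydroxyphenyl)-2-oxoethyl]-6-[(E)-5-hydroxy-4-methylpent-3-enyl]-2,3,4,7-tetrahydrooxepine-2-carboxylic acid
Conditions: HF·pyridine, pyridine/THF, 0 to 23 °C, Ar
Reagents that add atoms: none
Why: Fluoride-driven cleavage of both Si–O bonds in a mildly acidic medium should free the phenol and the allylic alcohol without enolising the beta-alkoxy ketone or oxidising the hydroquinone.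

**Compound list**
1 | 5-bromo-2-methylpent-2-ene | CC(C)=CCCBr | starting material
2 | (E)-5-bromo-2-methylpent-2-en-1-ol | C/C(=C\CCBr)CO | intermediate
3 | (E)-(5-bromo-2-methylpent-2-enyloxy)(tert-butyl)dimethylsilane | C/C(=C\CCBr)CO[Si](C)(C)C(C)(C)C | intermediate
4 | prop-2-yn-1-ol | C#CCO | starting material
5 | (E)-[5-(tert-butyldimethylsilyloxy)-4-methylpent-3-enyl]magnesium bromide | C/C(=C\CC[Mg]Br)CO[Si](C)(C)C(C)(C)C | intermediate
6 | chloromagnesium prop-2-yn-1-olate | C#CCO[Mg]Cl | intermediate
7 | five-membered alkenylmagnesium alkoxide chelate (Mg bound to the terminal alkene carbon and to oxygen) | C/C(=C\CCC1=C[Mg]OC1)CO[Si](C)(C)C(C)(C)C | intermediate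
8 | (E)-7-(tert-butyldimethylsilyloxy)-6-methyl-2-methylidenehept-5-en-1-ol | C/C(=C\CCC(=C)CO)CO[Si](C)(C)C(C)(C)C | intermediate
9 | tert-butyl (E)-7-(tert-butyldimethylsilyloxy)-6-methyl-2-methylidenehept-5-enyl carbonate | C/C(=C\CCC(=C)COC(=O)OC(C)(C)C)CO[Si](C)(C)C(C)(C)C | intermediate
10 | S-tert-butyl thioacetate | CC(=O)SC(C)(C)C | starting material
11 | lithium enolate of S-tert-butyl thioacetate | C=C(O[Li])SC(C)(C)C | intermediate
12 | 1-(tert-butylsulfanyl)-1-(trimethylsilyloxy)ethene | C=C(O[Si](C)(C)C)SC(C)(C)C | intermediate
13 | dimethyl oxalate | COC(=O)C(=O)OC | starting material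
14 | but-3-enylmagnesium bromide | C=CCC[Mg]Br | starting material
15 | methyl 2-oxohex-5-enoate | C=CCCC(=O)C(=O)OC | intermediate
16 | methyl (2R)-2-[2-(tert-butylsulfanyl)-2-oxoethyl]-2-(trimethylsilyloxy)hex-5-enoate | C=CCC[C@@](CC(=O)SC(C)(C)C)(C(=O)OC)O[Si](C)(C)C | intermediate
17 | methyl (2R)-2-[2-(tert-butylsulfanyl)-2-oxoethyl]-2-hydroxyhex-5-enoate | C=CCC[C@@](CC(=O)SC(C)(C)C)(C(=O)OC)O | intermediate
18 | methyl (2R)-2-[2-(tert-butylsulfanyl)-2-oxoethyl]-2-[(E)-7-(tert-butyldimethylsilyloxy)-6-methyl-2-methylidenehept-5-enyloxy]hex-5-enoate | C=CCC[C@@](CC(=O)SC(C)(C)C)(C(=O)OC)OCC(=C)CC/C=C(\C)CO[Si](C)(C)C(C)(C)C | intermediate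
19 | methyl (2R)-2-[2-(tert-butylsulfanyl)-2-oxoethyl]-6-[(E)-5-(tert-butyldimethylsilyloxy)-4-methylpent-3-enyl]-2,3,4,7-tetrahydrooxepine-2-carboxylate | C/C(=C\CCC1=CCC[C@@](CC(=O)SC(C)(C)C)(C(=O)OC)OC1)CO[Si](C)(C)C(C)(C)C | intermediate
20 | (2R)-2-(carboxymethyl)-6-[(E)-5-(tert-butyldimethylsilyloxy)-4-methylpent-3-enyl]-2,3,4,7-tetrahydrooxepine-2-carboxylic acid | C/C(=C\CCC1=CCC[C@@](CC(=O)O)(C(=O)O)OC1)CO[Si](C)(C)C(C)(C)C | intermediate
21 | (5R)-8-[(E)-5-(tert-butyldimethylsilyloxy)-4-methylpent-3-enyl]-2,6-dioxaspiro[4.6]undec-8-ene-1,3-dione | C/C(=C\CCC1=CCC[C@@](CC2=O)(C(=O)O2)OC1)CO[Si](C)(C)C(C)(C)C | intermediate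
22 | hydroquinone | Oc1ccc(O)cc1 | starting material
23 | 4-(tert-butyldimethylsilyloxy)phenol | Oc1ccc(O[Si](C)(C)C(C)(C)C)cc1 | intermediate
24 | (2R)-2-{2-[4-(tert-butyldimethylsilyloxy)phenoxy]-2-oxoethyl}-6-[(E)-5-(tert-butyldimethylsilyloxy)-4-methylpent-3-enyl]-2,3,4,7-tetrahydrooxepine-2-carboxylic acid | C/C(=C\CCC1=CCC[C@@](CC(=O)Oc2ccc(O[Si](C)(C)C(C)(C)C)cc2)(C(=O)O)OC1)CO[Si](C)(C)C(C)(C)C | intermediate
25 | (2R)-2-{2-[5-(tert-butyldimethylsilyloxy)-2-hydroxyphenyl]-2-oxoethyl}-6-[(E)-5-(tert-butyldimethylsilyloxy)-4-methylpent-3-enyl]-2,3,4,7-tetrahydrooxepine-2-carboxylic acid | C/C(=C\CCC1=CCC[C@@](CC(=O)c2cc(O[Si](C)(C)C(C)(C)C)ccc2O)(C(=O)O)OC1)CO[Si](C)(C)C(C)(C)C | intermediate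
26 | (2R)-2-[2-(2,5-dihydroxyphenyl)-2-oxoethyl]-6-[(E)-5-hydroxy-4-methylpent-3-enyl]-2,3,4,7-tetrahydrooxepine-2-carboxylic acid | C/C(=C\CCC1=CCC[C@@](CC(=O)c2cc(O)ccc2O)(C(=O)O)OC1)CO | target

**Step count**
- Total step count: 14.
- Longest linear sequence: 10 steps (steps 1, 2, 3, 4, 8, 9, 10, 11, 13, 14).

**Steps most likely to fail**

1. Step 13.
   - What may go wrong: the acyl/phenoxyl radical pair may escape from the solvent cage with loss of the acyl group. The strongly absorbing product may screen the light. Triplet sensitisation may scramble the E geometry of the side-chain alkene. The phenol may attack the hindered carbonyl of the anhydride.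
   - Fallback: a thermal, organometallic acyl transfer that sets out from 21 and 22 and comes back at 26. Hydroquinone 22 is converted with MOMCl and i-Pr2NEt into 1,4-bis(methoxymethoxy)benzene F1. This is ortho-lithiated (n-BuLi, TMEDA, THF, 0 °C) to the aryllithium F2 and transmetalated with ZnCl2 to the arylzinc chloride F3. Acylation of F3 with anhydride 21 under Ni(cod)2/2,2'-bipyridine catalysis (oxidative addition of zerovalent nickel at the less hindered acyl–oxygen bond, non-basic medium) should give the bis-MOM keto acid F4. Aqueous HCl in THF/i-PrOH then removes both MOM groups and the silyl ether to give 26.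

2. Step 8.
   - What may go wrong: the hindered, electron-poor alkoxide may capture the allylpalladium complex too slowly. The transient alkoxide may fragment by retro-aldol, followed by C-allylation of the released thioester enolate. Zerovalent palladium may insert into the thioester.
   - Fallback: an acid-catalysed alkylation in which no alkoxide and no metal are present, setting out from 8 and 17 and coming back at 18. Alcohol 8 is treated with Cl3CCN and catalytic DBU to give the allylic trichloroacetimidate F5. This alkylates tertiary alcohol 17 under catalytic TfOH in cyclohexane/CH2Cl2 at 0 °C to give 18.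

3. Step 3.
   - What may go wrong: carbometalation of the alkynyl alkoxide by the functionalised Grignard reagent may be sluggish or unselective. The Grignard reagent may be lost by protonation or homocoupling.
   - Fallback: a cross-coupling onto a preformed 2-haloallyl alcohol in place of alkyne carbometalation, setting out from 3 and coming back at 8. Zinc insertion into bromide 3 (Zn dust, LiCl, THF, 50 °C) gives the alkylzinc bromide F6. This is added slowly to commercial 2-bromoprop-2-en-1-ol under Negishi conditions that tolerate a free hydroxyl group (Pd(OAc)2, SPhos, THF, 23 °C) to give 8.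

**Further compounds**
F1 | step 13 | 1,4-bis(methoxymethoxy)benzene | COCOc1ccc(OCOC)cc1
F2 | step 13 | [2,5-bis(methoxymethoxy)phenyl]lithium | [Li]c1cc(OCOC)ccc1OCOC
F3 | step 13 | [2,5-bis(methoxymethoxy)phenyl]zinc chloride | Cl[Zn]c1cc(OCOC)ccc1OCOC
F4 | step 13 | (2R)-2-{2-[2,5-bis(methoxymethoxy)phenyl]-2-oxoethyl}-6-[(E)-5-(tert-butyldimethylsilyloxy)-4-methylpent-3-enyl]-2,3,4,7-tetrahydrooxepine-2-carboxylic acid | C/C(=C\CCC1=CCC[C@@](CC(=O)c2cc(OCOC)ccc2OCOC)(C(=O)O)OC1)CO[Si](C)(C)C(C)(C)C
F5 | step 8 | (E)-7-(tert-butyldimethylsilyloxy)-6-methyl-2-methylidenehept-5-enyl 2,2,2-trichloroacetimidate | C/C(=C\CCC(=C)COC(=N)C(Cl)(Cl)Cl)CO[Si](C)(C)C(C)(C)C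
F6 | step 3 | (E)-[5-(tert-butyldimethylsilyloxy)-4-methylpent-3-enyl]zinc bromide | C/C(=C\CC[Zn]Br)CO[Si](C)(C)C(C)(C)C
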